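**Retrosynthetic overview**

1. Target 33 ← oxidation of primary alcohol 31 (TEMPO/PhI(OAc)2, then NaClO2) ← Sonogashira coupling of dioxane alkyne 25 with (E)-iodoalkene 30 (from undec-10-en-2-one by cross-metathesis and iododeboronation).
2. Feature: with the ring numbered O1, O2, C3 (methoxy ketal), C4, C5, C6 (bearing the acid arm C7–C8), C3 lies three CH2 groups from the chain C≡C. C3, these three CH2 and the alkyne are the six carbons of hexa-1,5-diyne, so C3 travels as an alkyne carbon at the ketone oxidation level without a carbonyl.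
3. The 1,2-dioxane is the only ring and is closed once, in step 13: hydroperoxy diyne 20 and methanol under Hg(OTf)2 catalysis form C3–O2 and C3–OMe.
4. 20 ← SN2 inversion at the future C6 of mesylate 14 by masked hydroperoxide 17 ← alcohol 13 ← acetylide of mono-silylated hexa-1,5-diyne 10 plus iodide 7 ← lipase desymmetrization of diethyl 3-hydroxypentanedioate 1.

Key step: step 13

Assumption: Candida antarctica lipase B is taken to hydrolyse diethyl 3-hydroxypentanedioate to the (S)-half-ester, the substrate for which this sense is established, so the diethyl ester is used in place of the dimethyl ester.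

Abbreviations: TBDPS = tert-butyldiphenylsilyl, TES = triethylsilyl, TIPS = triisopropylsilyl.

**Route**

Step 1
Reactants: 1 diethyl 3-hydroxypentanedioate
Product: 2 (S)-5-ethoxy-3-hydroxy-5-oxopentanoic acid
Conditions: immobilized Candida antarctica lipase B (Novozym 435), phosphate buffer pH 7, 30 °C; acidify to pH 2, extract
Reagents that add atoms: water, O
Why: Enzymatic desymmetrization of a prochiral diester (enantiotopic-group-selective hydrolysis), in which the lipase should cleave one ester arm only and so set the carbinol centre as S.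

Step 2
Reactants: 2 (S)-5-ethoxy-3-hydroxy-5-oxopentanoic acid
Product: 3 ethyl (S)-3,5-dihydroxypentanoate
Conditions: BH3·SMe2, B(OMe)3, THF, 0 °C to rt; MeOH quench; used crude
Reagents that add atoms: none
Why: Chemoselective borane reduction, since borane reduces a carboxylic acid much faster than an ester; the stereocentre is untouched and the lactonization-prone diol is carried on at once.

Step 3
Reactants: 3 ethyl (S)-3,5-dihydroxypentanoate
Product: 5 ethyl (S)-5-[(tert-butyldiphenylsilyl)oxy]-3-[(triethylsilyl)oxy]pentanoate, via mono-TBDPS ether 4 (not isolated)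
Conditions: tBuPh2SiCl (1.05 equiv), imidazole, CH2Cl2, 0 °C; then Et3SiCl, 0 °C to rt
Reagents that add atoms: tert-butyl(chloro)diphenylsilane, CC(C)(C)[Si](Cl)(c1ccccc1)c1ccccc1; chlorotriethylsilane, CC[Si](Cl)(CC)CC
Why: Sequential one-flask silylation, in which the bulky tBuPh2SiCl should react only at the primary hydroxyl and Et3SiCl then caps the secondary one, giving two silyl ethers of very different acid lability.

Step 4
Reactants: 5 ethyl (S)-5-[(tert-butyldiphenylsilyl)oxy]-3-[(triethylsilyl)oxy]pentanoate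
Product: 6 (R)-5-[(tert-butyldiphenylsilyl)oxy]-3-[(triethylsilyl)oxy]pentan-1-ol
Conditions: iBu2AlH (2.2 equiv), CH2Cl2, −78 to 0 °C; Rochelle salt work-up
Reagents that add atoms: none
Why: Hydride reduction of the ester to the primary alcohol; both silyl ethers are inert and the descriptor changes only through priority order.

Step 5
Reactants: 6 (R)-5-[(tert-butyldiphenylsilyl)oxy]-3-[(triethylsilyl)oxy]pentan-1-ol
Product: 7 tert-butyl{[(3S)-5-iodo-3-[(triethylsilyl)oxy]pentyl]oxy}diphenylsilane
Conditions: PPh3, I2, imidazole, CH2Cl2, 0 °C to rt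
Reagents that add atoms: iodine, II
Why: Appel-type iodination of the primary alcohol by SN2 displacement of the activated oxygen, with imidazole buffering the medium so that the TES ether survives.

Step 6
Reactants: 8 hexa-1,5-diyne
Product: 10 (hexa-1,5-diyn-1-yl)tri(propan-2-yl)silane, via lithium hexa-1,5-diyn-1-ide 9 (not isolated)
Conditions: 8 (2.5 equiv), nBuLi (1.0 equiv), THF, −78 °C; iPr3SiOTf, −78 to 0 °C
Reagents that add atoms: triisopropylsilyl trifluoromethanesulfonate, CC(C)[Si](OS(=O)(=O)C(F)(F)F)(C(C)C)C(C)C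
Why: Statistical mono-C-silylation of the symmetric diyne through its mono-lithium acetylide, with the diyne in excess so that the mono-silyl compound dominates and is separable by distillation.

Step 7
Reactants: 10 (hexa-1,5-diyn-1-yl)tri(propan-2-yl)silane; 7 tert-butyl{[(3S)-5-iodo-3-[(triethylsilyl)oxy]pentyl]oxy}diphenylsilane
Product: 12 (R)-1-[(tert-butyldiphenylsilyl)oxy]-3-[(triethylsilyl)oxy]-11-(triisopropylsilyl)undeca-6,10-diyne, via lithium acetylide 11 (not isolated)
Conditions: 10 (1.3 equiv), nBuLi, THF, −78 °C; then 7, DMPU, −78 °C to rt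
Reagents that add atoms: none
Why: SN2 alkylation of a lithium acetylide by a primary iodide in THF/DMPU, a standard C(sp)–C(sp3) bond formation that leaves the remote silyloxy stereocentre untouched.

Step 8
Reactants: 12 (R)-1-[(tert-butyldiphenylsilyl)oxy]-3-[(triethylsilyl)oxy]-11-(triisopropylsilyl)undeca-6,10-diyne
Product: 13 (R)-1-[(tert-butyldiphenylsilyl)oxy]-11-(triisopropylsilyl)undeca-6,10-diyn-3-ol
Conditions: pyridinium 4-toluenesulfonate (0.1 equiv), MeOH/CH2Cl2, 0 °C to rt
Reagents that add atoms: none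
Why: Acid-catalysed methanolysis cleaves the secondary TES ether selectively, the primary TBDPS ether and the C-silyl alkyne being far more stable to this weak acid.

Step 9
Reactants: 13 (R)-1-[(tert-butyldiphenylsilyl)oxy]-11-(triisopropylsilyl)undeca-6,10-diyn-3-ol
Product: 14 (R)-1-[(tert-butyldiphenylsilyl)oxy]-11-(triisopropylsilyl)undeca-6,10-diyn-3-yl methanesulfonate
Conditions: MsCl, Et3N, CH2Cl2, 0 °C
Reagents that add atoms: methanesulfonyl chloride, CS(=O)(=O)Cl
Why: O-Sulfonylation of the secondary alcohol, with retention at carbon because only the O–H bond reacts.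

Step 10
Reactants: 15 2,3-dimethylbut-2-ene
Product: 17 2-hydroperoxy-2-methoxypropane, via acetone O-oxide 16 (not isolated)
Conditions: O3, MeOH/CH2Cl2, −78 °C; N2 purge; used as a solution
Reagents that add atoms: ozone, [O-][O+]=O; methanol, CO
Why: Ozonolysis of a tetrasubstituted alkene in methanol, in which Criegee cleavage gives acetone and the carbonyl oxide 16 that methanol traps as the α-methoxy hydroperoxide.

Step 11
Reactants: 14 (R)-1-[(tert-butyldiphenylsilyl)oxy]-11-(triisopropylsilyl)undeca-6,10-diyn-3-yl methanesulfonate; 17 2-hydroperoxy-2-methoxypropane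
Product: 19 tert-butyl{[(3S)-3-[(2-methoxypropan-2-yl)peroxy]-11-(triisopropylsilyl)undeca-6,10-diyn-1-yl]oxy}diphenylsilane, via caesium peroxide salt 18 (not isolated)
Conditions: 17 (3 equiv), CsOH·H2O (1.5 equiv), DMF, 0 °C to rt
Reagents that add atoms: none
Why: SN2 displacement of a secondary sulfonate by a peroxide anion (an α-effect nucleophile of low basicity) with inversion from R to S at the future C6, the excess of 17 keeping free hydroxide low so that the silyl groups survive.

Step 12
Reactants: 19 tert-butyl{[(3S)-3-[(2-methoxypropan-2-yl)peroxy]-11-(triisopropylsilyl)undeca-6,10-diyn-1-yl]oxy}diphenylsilane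
Product: 20 (S)-tert-butyl{[3-hydroperoxy-11-(triisopropylsilyl)undeca-6,10-diyn-1-yl]oxy}diphenylsilane
Conditions: AcOH/THF/H2O (3:1:1), rt
Reagents that add atoms: none
Why: Mild aqueous-acid hydrolysis of the mixed peroxyketal at its ketal carbon releases the secondary hydroperoxide without touching the C–O bond at the stereocentre or the silyl groups.

Step 13
Reactants: 20 (S)-tert-butyl{[3-hydroperoxy-11-(triisopropylsilyl)undeca-6,10-diyn-1-yl]oxy}diphenylsilane
Product: 24 tert-butyl{2-[(3S,6R)-6-methoxy-6-[5-(triisopropylsilyl)pent-4-yn-1-yl]-1,2-dioxan-3-yl]ethoxy}diphenylsilane, via vinylmercury triflate 21 (not isolated), via enol peroxide 22 (not isolated), via peroxycarbenium triflate 23 (not isolated)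
Conditions: Hg(OTf)2 (5 mol %), MeOH/CH2Cl2 (1:1), 0 °C, dark; Et3N quench
Reagents that add atoms: methanol, CO
Why: Proposed new method: divalent mercury binds the internal alkyne as a π-complex and the terminal hydroperoxide oxygen adds anti to the proximal alkyne carbon (the future C3, bond C3–O2) to give vinylmercury species 21, the TfOH set free protodemercurates it to the exocyclic enol peroxide 22, and C-protonation of 22 gives the peroxycarbenium ion 23 that methanol captures (bond C3–OMe). The closest known reaction types are the cycloperoxymercuration of alkenyl hydroperoxides with Hg(OAc)2 and the cycloketalization of alkynols in methanol with Hg(OTf)2 or Ph3PAuNTf2 (monovalent gold), but a hydroperoxide as internal nucleophile toward a metal-activated alkyne has not been shown. The single ring is closed in the 6-exo-dig mode, which places the oxygen on the proximal alkyne carbon and is preferred over 7-endo attack on the distal one. The C6 stereocentre is carried unchanged from 20, and the new C3 centre is set under thermodynamic control because methanol capture of 23 is reversible in the acidic medium: the (R)-epimer has the methoxy group axial (anomeric stabilization by O2) and both carbon chains equatorial. The step needs chemoselectivity between the two alkynes and between hydroperoxide and methanol as first nucleophile, which the bulky TIPS cap on the distal alkyne and the intramolecular six-membered closure should secure. Divalent mercury is chosen because it is not a one-electron redox partner for a hydroperoxide, unlike copper or iron salts.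

Step 14
Reactants: 24 tert-butyl{2-[(3S,6R)-6-methoxy-6-[5-(triisopropylsilyl)pent-4-yn-1-yl]-1,2-dioxan-3-yl]ethoxy}diphenylsilane
Product: 25 2-[(3S,6R)-6-methoxy-6-(pent-4-yn-1-yl)-1,2-dioxan-3-yl]ethan-1-ol
Conditions: Bu4NF, AcOH (1:1), THF, 0 °C to rt
Reagents that add atoms: none
Why: Fluoride-mediated desilylation cleaves both the O–Si ether and the C(sp)–Si bond, and acetic acid buffering keeps the medium too weakly basic for Kornblum–DeLaMare-type fragmentation of the dioxane.

Step 15
Reactants: 26 undec-10-en-2-one; 27 4,4,5,5-tetramethyl-2-vinyl-1,3,2-dioxaborolane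
Product: 28 (E)-11-(4,4,5,5-tetramethyl-1,3,2-dioxaborolan-2-yl)undec-10-en-2-one
Conditions: second-generation Grubbs catalyst RuCl2(=CHPh)(H2IMes)(PCy3) (3 mol %), 27 (2.5 equiv), CH2Cl2, 40 °C
Reagents that add atoms: none
Why: Olefin cross-metathesis of a terminal alkene with a vinylboronate, which is known to favour the (E)-alkenylboronate and tolerates ketones.

Step 16
Reactants: 28 (E)-11-(4,4,5,5-tetramethyl-1,3,2-dioxaborolan-2-yl)undec-10-en-2-one
Product: 30 (E)-11-iodoundec-10-en-2-one, via borate ate complex 29 (not isolated)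
Conditions: NaOMe (1.1 equiv), MeOH/THF, −78 °C; ICl (1.0 equiv), CH2Cl2, −78 °C; aq Na2S2O3
Reagents that add atoms: iodine monochloride, ClI
Why: Stereoretentive iododeboronation, in which the methoxide ate complex 29 is iodinated at the boron-bearing carbon with retention of the E geometry, and at −78 °C with one equivalent of each reagent the methyl ketone should not enolize.

Step 17
Reactants: 25 2-[(3S,6R)-6-methoxy-6-(pent-4-yn-1-yl)-1,2-dioxan-3-yl]ethan-1-ol; 30 (E)-11-iodoundec-10-en-2-one
Product: 31 (E)-16-[(3R,6S)-6-(2-hydroxyethyl)-3-methoxy-1,2-dioxan-3-yl]hexadec-10-en-12-yn-2-one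
Conditions: Pd(PPh3)4 (zerovalent palladium, 5 mol %), CuI (10 mol %), iPr2NH, THF, degassed, rt
Reagents that add atoms: none
Why: Sonogashira coupling of the terminal alkyne with the (E)-iodoalkene (zerovalent palladium with monovalent copper as co-catalyst) at room temperature with retention of alkene geometry, a coupling that unactivated dialkyl peroxides are known to tolerate.

Step 18
Reactants: 31 (E)-16-[(3R,6S)-6-(2-hydroxyethyl)-3-methoxy-1,2-dioxan-3-yl]hexadec-10-en-12-yn-2-one
Product: 32 2-[(3S,6R)-6-methoxy-6-[(E)-15-oxohexadec-6-en-4-yn-1-yl]-1,2-dioxan-3-yl]acetaldehyde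
Conditions: TEMPO (2,2,6,6-tetramethylpiperidin-1-oxyl, 10 mol %), PhI(OAc)2 (1.2 equiv), CH2Cl2, rt; used crude
Reagents that add atoms: none
Why: Oxoammonium-mediated oxidation of the primary alcohol, which does not touch the ketone, enyne or peroxide and stops at the aldehyde in the absence of water.

Step 19
Reactants: 32 2-[(3S,6R)-6-methoxy-6-[(E)-15-oxohexadec-6-en-4-yn-1-yl]-1,2-dioxan-3-yl]acetaldehyde
Product: 33 2-[(3S,6R)-6-methoxy-6-[(E)-15-oxohexadec-6-en-4-yn-1-yl]-1,2-dioxan-3-yl]acetic acid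
Conditions: NaClO2, NaH2PO4, 2-methylbut-2-ene, tBuOH/H2O, 0 °C to rt
Reagents that add atoms: sodium chlorite, [Na+].[O-]Cl=O
Why: Pinnick oxidation of the aldehyde to the acid under buffered conditions, the alkene scavenger removing HOCl so that the enyne, the peroxyketal and the C6 stereocentre are not affected.

**Compound list**

1 | diethyl 3-hydroxypentanedioate | CCOC(=O)CC(O)CC(=O)OCC | starting material
2 | (S)-5-ethoxy-3-hydroxy-5-oxopentanoic acid | CCOC(=O)C[C@@H](O)CC(=O)O | intermediate
3 | ethyl (S)-3,5-dihydroxypentanoate | CCOC(=O)C[C@@H](O)CCO | intermediate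
4 | ethyl (S)-5-[(tert-butyldiphenylsilyl)oxy]-3-hydroxypentanoate | CCOC(=O)C[C@@H](O)CCO[Si](c1ccccc1)(c1ccccc1)C(C)(C)C | intermediate
5 | ethyl (S)-5-[(tert-butyldiphenylsilyl)oxy]-3-[(triethylsilyl)oxy]pentanoate | CCOC(=O)C[C@@H](O[Si](CC)(CC)CC)CCO[Si](c1ccccc1)(c1ccccc1)C(C)(C)C | intermediate
6 | (R)-5-[(tert-butyldiphenylsilyl)oxy]-3-[(triethylsilyl)oxy]pentan-1-ol | OCC[C@@H](O[Si](CC)(CC)CC)CCO[Si](c1ccccc1)(c1ccccc1)C(C)(C)C | intermediate
7 | tert-butyl{[(3S)-5-iodo-3-[(triethylsilyl)oxy]pentyl]oxy}diphenylsilane | ICC[C@@H](O[Si](CC)(CC)CC)CCO[Si](c1ccccc1)(c1ccccc1)C(C)(C)C | intermediate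
8 | hexa-1,5-diyne | C#CCCC#C | starting material
9 | lithium hexa-1,5-diyn-1-ide | [Li]C#CCCC#C | intermediate
10 | (hexa-1,5-diyn-1-yl)tri(propan-2-yl)silane | C#CCCC#C[Si](C(C)C)(C(C)C)C(C)C | intermediate
11 | lithium 6-[tri(propan-2-yl)silyl]hexa-1,5-diyn-1-ide | [Li]C#CCCC#C[Si](C(C)C)(C(C)C)C(C)C | intermediate
12 | (R)-1-[(tert-butyldiphenylsilyl)oxy]-3-[(triethylsilyl)oxy]-11-(triisopropylsilyl)undeca-6,10-diyne | CC(C)[Si](C(C)C)(C(C)C)C#CCCC#CCC[C@@H](O[Si](CC)(CC)CC)CCO[Si](c1ccccc1)(c1ccccc1)C(C)(C)C | intermediate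
13 | (R)-1-[(tert-butyldiphenylsilyl)oxy]-11-(triisopropylsilyl)undeca-6,10-diyn-3-ol | CC(C)[Si](C(C)C)(C(C)C)C#CCCC#CCC[C@@H](O)CCO[Si](c1ccccc1)(c1ccccc1)C(C)(C)C | intermediate
14 | (R)-1-[(tert-butyldiphenylsilyl)oxy]-11-(triisopropylsilyl)undeca-6,10-diyn-3-yl methanesulfonate | CC(C)[Si](C(C)C)(C(C)C)C#CCCC#CCC[C@@H](OS(C)(=O)=O)CCO[Si](c1ccccc1)(c1ccccc1)C(C)(C)C | intermediate
15 | 2,3-dimethylbut-2-ene | CC(C)=C(C)C | starting material
16 | acetone O-oxide (propan-2-one O-oxide) | CC(C)=[O+][O-] | intermediate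
17 | 2-hydroperoxy-2-methoxypropane | COC(C)(C)OO | intermediate
18 | caesium 2-methoxypropan-2-yl peroxide | [Cs+].COC(C)(C)O[O-] | intermediate
19 | tert-butyl{[(3S)-3-[(2-methoxypropan-2-yl)peroxy]-11-(triisopropylsilyl)undeca-6,10-diyn-1-yl]oxy}diphenylsilane | CC(C)[Si](C(C)C)(C(C)C)C#CCCC#CCC[C@H](OOC(C)(C)OC)CCO[Si](c1ccccc1)(c1ccccc1)C(C)(C)C | intermediate
20 | (S)-tert-butyl{[3-hydroperoxy-11-(triisopropylsilyl)undeca-6,10-diyn-1-yl]oxy}diphenylsilane | CC(C)(C)[Si](c1ccccc1)(c1ccccc1)OCC[C@@H](OO)CCC#CCCC#C[Si](C(C)C)(C(C)C)C(C)C | intermediate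
21 | {(1E)-1-[(6S)-6-{2-[(tert-butyldiphenylsilyl)oxy]ethyl}-1,2-dioxan-3-ylidene]-5-(triisopropylsilyl)pent-4-yn-1-yl}mercury trifluoromethanesulfonate | CC(C)[Si](C(C)C)(C(C)C)C#CCC/C([Hg]OS(=O)(=O)C(F)(F)F)=C1/CC[C@@H](CCO[Si](c2ccccc2)(c2ccccc2)C(C)(C)C)OO1 | intermediate
22 | tert-butyl(2-{(3S,6Z)-6-[5-(triisopropylsilyl)pent-4-yn-1-ylidene]-1,2-dioxan-3-yl}ethoxy)diphenylsilane | CC(C)[Si](C(C)C)(C(C)C)C#CCC/C=C1/CC[C@@H](CCO[Si](c2ccccc2)(c2ccccc2)C(C)(C)C)OO1 | intermediate
23 | (6S)-6-{2-[(tert-butyldiphenylsilyl)oxy]ethyl}-3-[5-(triisopropylsilyl)pent-4-yn-1-yl]-5,6-dihydro-4H-1,2-dioxin-2-ium trifluoromethanesulfonate (ring peroxycarbenium ion, C3=O2+) | CC(C)[Si](C(C)C)(C(C)C)C#CCCCC1=[O+]O[C@H](CCO[Si](c2ccccc2)(c2ccccc2)C(C)(C)C)CC1.[O-]S(=O)(=O)C(F)(F)F | intermediate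
24 | tert-butyl{2-[(3S,6R)-6-methoxy-6-[5-(triisopropylsilyl)pent-4-yn-1-yl]-1,2-dioxan-3-yl]ethoxy}diphenylsilane | CO[C@@]1(CCCC#C[Si](C(C)C)(C(C)C)C(C)C)CC[C@@H](CCO[Si](c2ccccc2)(c2ccccc2)C(C)(C)C)OO1 | intermediate
25 | 2-[(3S,6R)-6-methoxy-6-(pent-4-yn-1-yl)-1,2-dioxan-3-yl]ethan-1-ol | CO[C@@]1(CCCC#C)CC[C@@H](CCO)OO1 | intermediate
26 | undec-10-en-2-one | CC(=O)CCCCCCCC=C | starting material
27 | 4,4,5,5-tetramethyl-2-vinyl-1,3,2-dioxaborolane | C=CB1OC(C)(C)C(C)(C)O1 | starting material
28 | (E)-11-(4,4,5,5-tetramethyl-1,3,2-dioxaborolan-2-yl)undec-10-en-2-one | CC(=O)CCCCCCC/C=C/B1OC(C)(C)C(C)(C)O1 | intermediate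
29 | sodium 2-methoxy-4,4,5,5-tetramethyl-2-[(E)-10-oxoundec-1-en-1-yl]-1,3,2-dioxaborolan-2-uide | [Na+].CO[B-]1(/C=C/CCCCCCCC(C)=O)OC(C)(C)C(C)(C)O1 | intermediate
30 | (E)-11-iodoundec-10-en-2-one | CC(=O)CCCCCCC/C=C/I | intermediate
31 | (E)-16-[(3R,6S)-6-(2-hydroxyethyl)-3-methoxy-1,2-dioxan-3-yl]hexadec-10-en-12-yn-2-one | CO[C@@]1(CCCC#C/C=C/CCCCCCCC(C)=O)CC[C@@H](CCO)OO1 | intermediate
32 | 2-[(3S,6R)-6-methoxy-6-[(E)-15-oxohexadec-6-en-4-yn-1-yl]-1,2-dioxan-3-yl]acetaldehyde | CO[C@@]1(CCCC#C/C=C/CCCCCCCC(C)=O)CC[C@@H](CC=O)OO1 | intermediate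
33 | 2-[(3S,6R)-6-methoxy-6-[(E)-15-oxohexadec-6-en-4-yn-1-yl]-1,2-dioxan-3-yl]acetic acid | CO[C@@]1(CCCC#C/C=C/CCCCCCCC(C)=O)CC[C@@H](CC(=O)O)OO1 | target

**Step count**

Total: 19 steps. Longest linear sequence: 15 steps (steps 1–5, 7–9, 11–14, 17–19).

**Steps most likely to fail**

1. Step 13 (key step). What may go wrong:
- metal- or acid-induced decomposition of the hydroperoxide before it cyclizes;
- intermolecular methanol addition to the alkyne, or 7-endo closure, outrunning the 6-exo closure;
- rearrangement of the enol peroxide before it is protonated.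

Fallback with known chemistry, setting out from alcohol 13 and rejoining at 24:
- Hydroxyl-assisted hydration of the internal alkyne of 13 (Ph3PAuNTf2, monovalent gold, 2 mol %, wet THF; 5-exo-dig attack of the γ-hydroxyl, then hydrolysis of the enol ether) should put the carbonyl on the carbon destined to become the ketal carbon, giving (R)-1-[(tert-butyldiphenylsilyl)oxy]-3-hydroxy-11-(triisopropylsilyl)undec-10-yn-6-one F1.
- MsCl/Et3N would convert it into the keto mesylate (R)-1-[(tert-butyldiphenylsilyl)oxy]-6-oxo-11-(triisopropylsilyl)undec-10-yn-3-yl methanesulfonate F2.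
- HC(OMe)3 with pyridinium 4-toluenesulfonate in MeOH would give the dimethyl ketal (R)-1-[(tert-butyldiphenylsilyl)oxy]-6,6-dimethoxy-11-(triisopropylsilyl)undec-10-yn-3-yl methanesulfonate F3.
- Displacement with 17 and CsOH·H2O in DMF, as in step 11, would give with inversion tert-butyl{[(3S)-6,6-dimethoxy-3-[(2-methoxypropan-2-yl)peroxy]-11-(triisopropylsilyl)undec-10-yn-1-yl]oxy}diphenylsilane F4.
- Catalytic camphorsulfonic acid in MeOH/CH2Cl2 would exchange the 2-methoxyprop-2-yl group onto methanol and let the freed hydroperoxide close on the oxocarbenium ion of the dimethyl ketal. This acid-catalysed intramolecular peroxyketalization gives 24 under the same thermodynamic control at the ketal carbon.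

2. Step 11. What may go wrong:
- E2 elimination of the secondary mesylate outcompeting SN2;
- base-induced decay of the peroxide anion;
- partial loss of the TBDPS ether under hydroxide.

Fallback that makes the C6–O1 bond in a ring-closing mode, setting out from alcohol 13 and rejoining at 24 (steps 9 to 13 are bypassed):
- The ketal mesylate F3 is prepared from 13 through F1 and F2 as described above.
- Exchange of one methoxy group for a hydroperoxy group with anhydrous H2O2 in Et2O and pyridinium 4-toluenesulfonate would give the hydroperoxy ketal (3R)-1-[(tert-butyldiphenylsilyl)oxy]-6-hydroperoxy-6-methoxy-11-(triisopropylsilyl)undec-10-yn-3-yl methanesulfonate F5 (both ketal epimers).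
- KOtBu with 18-crown-6 in THF would close the dioxane by intramolecular 6-exo-tet displacement of the mesylate by the peroxy anion, with inversion at the carbinol carbon. This should give 24 together with its ketal epimer tert-butyl{2-[(3S,6S)-6-methoxy-6-[5-(triisopropylsilyl)pent-4-yn-1-yl]-1,2-dioxan-3-yl]ethoxy}diphenylsilane F6.
- Brief treatment with camphorsulfonic acid in MeOH would equilibrate F6 to 24.

3. Step 16. What may go wrong:
- α-iodination of the methyl ketone through its enolate;
- erosion of alkene geometry if halogen addition precedes borate formation.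

Fallback setting out from 26 and rejoining at 30:
- Ozonolysis of 26 (O3, CH2Cl2, −78 °C; PPh3) would give 9-oxodecanal F7.
- Aldehyde-selective, E-selective Takai olefination (CrCl2, divalent chromium, with CHI3 in THF/1,4-dioxane, 0 °C to rt) would convert F7 into 30 without any base or electrophilic halogen near the ketone.

**Further compounds**

F1 | step 13 | (R)-1-[(tert-butyldiphenylsilyl)oxy]-3-hydroxy-11-(triisopropylsilyl)undec-10-yn-6-one | CC(C)[Si](C(C)C)(C(C)C)C#CCCCC(=O)CC[C@@H](O)CCO[Si](c1ccccc1)(c1ccccc1)C(C)(C)C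
F2 | step 13 | (R)-1-[(tert-butyldiphenylsilyl)oxy]-6-oxo-11-(triisopropylsilyl)undec-10-yn-3-yl methanesulfonate | CC(C)[Si](C(C)C)(C(C)C)C#CCCCC(=O)CC[C@@H](OS(C)(=O)=O)CCO[Si](c1ccccc1)(c1ccccc1)C(C)(C)C
F3 | step 13 | (R)-1-[(tert-butyldiphenylsilyl)oxy]-6,6-dimethoxy-11-(triisopropylsilyl)undec-10-yn-3-yl methanesulfonate | CC(C)[Si](C(C)C)(C(C)C)C#CCCCC(OC)(OC)CC[C@@H](OS(C)(=O)=O)CCO[Si](c1ccccc1)(c1ccccc1)C(C)(C)C
F4 | step 13 | tert-butyl{[(3S)-6,6-dimethoxy-3-[(2-methoxypropan-2-yl)peroxy]-11-(triisopropylsilyl)undec-10-yn-1-yl]oxy}diphenylsilane | CC(C)[Si](C(C)C)(C(C)C)C#CCCCC(OC)(OC)CC[C@H](OOC(C)(C)OC)CCO[Si](c1ccccc1)(c1ccccc1)C(C)(C)C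
F5 | step 11 | (3R)-1-[(tert-butyldiphenylsilyl)oxy]-6-hydroperoxy-6-methoxy-11-(triisopropylsilyl)undec-10-yn-3-yl methanesulfonate | CC(C)[Si](C(C)C)(C(C)C)C#CCCCC(OC)(OO)CC[C@@H](OS(C)(=O)=O)CCO[Si](c1ccccc1)(c1ccccc1)C(C)(C)C
F6 | step 11 | tert-butyl{2-[(3S,6S)-6-methoxy-6-[5-(triisopropylsilyl)pent-4-yn-1-yl]-1,2-dioxan-3-yl]ethoxy}diphenylsilane | CO[C@]1(CCCC#C[Si](C(C)C)(C(C)C)C(C)C)CC[C@@H](CCO[Si](c2ccccc2)(c2ccccc2)C(C)(C)C)OO1
F7 | step 16 | 9-oxodecanal | CC(=O)CCCCCCCC=O
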